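## Structural features

The target is a humulane-type diester. It has one eleven-membered carbocycle (C1 = acetoxy carbon, C11 = gem-dimethyl carbon) and, outside it, only the benzene ring of a 4-hydroxybenzoate.

Round the ring stand:
- the C1 acetate,
- a Z-trisubstituted C2=C3 alkene (methyl on C3),
- the C4 aroyloxy carbon,
- the doubly allylic C5 methylene,
- an E-trisubstituted C6=C7 alkene (methyl on C7),
- the methylenes C8–C10,
- the quaternary C11, which is bonded directly to C1.

The only two stereocentres, C1 (R) and C4 (R), are not neighbours. They stand 1,4 to each other across the Z alkene, and their oxygens lie on the same face of the ring.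

The fragile points are these:
- both esters are allylic and can ionise or undergo SN2′ attack;
- the Z-ene-1,4-diol stage can cyclodehydrate under acid to a bridged dihydrofuran;
- the C5 methylene lets C6=C7 slip into conjugation whenever C4 is a carbonyl;
- the phenol is free.

The real difficulty is threefold. A medium ring must be closed, a Z-trisubstituted alkene must be fixed between two carbinols (one of them, C1, neopentylic), and two different acyl groups must then be placed on two secondary allylic alcohols.

The key step exploits the cis C1–O/C4–O pair. One silicon atom can span both oxygens and put C2=C3 into a seven-membered 1,3-dioxa-2-silacyclohept-5-ene (Si–O–C1–C2=C3–C4–O), where only Z can exist. Because the C5–C11 chain already joins C1 and C4, the same bond also closes the eleven-membered ring.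

The steric gap between the neopentylic C1–OH and the ordinary C4–OH is used twice: for ordered attachment of silicon and for site-selective acylation.

## Logic of the disconnections

**24 ⇒ 23.** Only the phenol oxygen changes: its O–H becomes an O–acetyl bond. A free phenol would compete in both acylations, and the acetyl mask allows the aroyl unit to be bought as 21. The gain is that no reagent has to be prepared. The forward step must split an aryl acetate without touching the alkyl acetate at C1 or the alkyl benzoate at C4.

**23 ⇒ 22 ⇒ 20 + 21.** The acyl–oxygen bonds at O1 (acetate) and O4 (aroyl) are cut. They are made last because allylic esters would not survive organometallics, hydrides or fluoride. The gain is 20, an unprotected diol whose two hydroxyls differ strongly in hindrance. The demand is kinetic site selection. The larger acyl group enters first at the accessible O4, and the small acetyl is then forced onto the neopentylic O1.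

**20 ⇒ 19.** O1 and O4 are reconnected through two Si–O bonds. This converts the Z-geometry problem into a ring-size problem and protects both alcohols at once. The demand is that silicon be removed without ionising the bis-allylic diol, hence buffered fluoride.

**19 ⇒ 18.** C2=C3 is cut into a C1 vinyl and a C4 isopropenyl group. This is the only alkene whose geometry a small ring can dictate, and the cut removes the eleven-membered ring and the bicycle in one stroke. The gain is a monocyclic triene with two terminal alkenes and an inert trisubstituted one. The demands are that metathesis occur only at the terminal alkenes, that it run transannularly, and that 18 carry the cis (1R,4R) relationship.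

**18 ⇒ 15 + 16.** Both Si–O bonds are cut. The gain is an open-chain diol. The demand is serious, because the forward step is itself a twelve-membered ring closure. Silicon must first be placed completely on O4, so that no unhindered hydroxyl remains as an intermolecular partner. Only then is it closed onto O1 at high dilution.

**15 ⇒ 14.** The C1–H and C4–H bonds are cut. Both carbinols come from ketones because one catalyst enantiomer serves both sites: the tert-alkyl group is the large group at C1 and isopropenyl is the large group at C4. The gain is an achiral precursor and both stereocentres in a single operation, with statistical enrichment of the enantiomer. The demand is 1,2-reduction of two sensitive enones without alkene migration, conjugate reduction or hydroboration.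

**14 ⇒ 13 ⇒ 12.** The C3–C4 bond is cut (isopropenyl nucleophile plus C4 aldehyde). The double oxidation is placed after it, so the vinyl ketone and the skipped enone exist for one step only. The gain is that no protecting group is needed. The demand is clean addition to a β,γ-unsaturated, easily enolised aldehyde.

**12 ⇒ 11 ⇒ 7 + 8.** The C5–C6 and C7–CH3 bonds are cut. One carbometalation sets the E alkene and 8 supplies C4–C5. The gain is a terminal alkyne. There are three demands. C1 must already be at the alcohol level, because an ester would not survive Me3Al and n-BuLi. The alkyne must react before the C1 vinyl group. The later oxidation must pick the primary alcohol.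

**7 ⇒ 6 ⇒ 5.** The C1–C2 bond is cut (vinyl nucleophile plus neopentylic aldehyde), and the aldehyde is traced to the ester. No stereocontrol is demanded, since C1 is reset later. The demand is only to stop the ester reduction at the aldehyde.

**5 ⇒ 3 + 2; 2 ⇒ 1.** The C10–C11 bond is cut. Alkylating the enolate of 3 creates the quaternary carbon from two simple pieces. The demand is an electrophile reactive enough (iodide 2 from chloride 1) to outrun proton transfer from the alkyne.

## Other disconnections considered

**Alternative 1:** The cut is C1–C11, the most congested σ-bond of the ring.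

*Forward step.* CrCl2 (divalent chromium) would reduce the tertiary allylic chloride of (2Z,4R,6E,9E)-4-(tert-butyldimethylsilyloxy)-11-chloro-3,7,11-trimethyldodeca-2,6,9-trienal A1. The resulting allylchromium rests at the less substituted terminus C9 and attacks the aldehyde through C11. This gives (1R,2Z,4R,6E,9E)-4-(tert-butyldimethylsilyloxy)-3,7,11,11-tetramethylcycloundeca-2,6,9-trien-1-ol A2. Saturating C9=C10 would then give (1R,2Z,4R,6E)-4-(tert-butyldimethylsilyloxy)-3,7,11,11-tetramethylcycloundeca-2,6-dien-1-ol A3.

*In favour.*
- The quaternary carbon, the C1 carbinol and the ring arise together.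
- Attack through the more substituted allyl terminus is the normal mode.
- Chromium tolerates the silyl ether and the alkenes.
- The oxygens come out already differentiated (O4 silylated, O1 free), which is better than the chosen plan for the endgame.
- No tether has to be put on and taken off.

*Against.*
- The Z-enal of A1 is configurationally labile, so Z geometry is carried rather than enforced.
- A tertiary allylic chloride beside an enal is hard to make and to store.
- The C1 configuration would depend on a remote centre (C4) through a macrocyclic transition state that cannot be predicted.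
- Attack through C9 would give a nine-membered ring.
- C9=C10, next to the quaternary carbon, must be reduced selectively in a triene.

*Comparison.* Both plans stake everything on an unproven high-dilution medium-ring closure, and there they are equal. The chosen plan fixes both carbinols by reagent control before closure and gets Z from ring size. Alternative 1 is likely shorter around the closure but weaker on every stereochemical point.

**Alternative 2:** Retrosynthetically C4–C5 is cut and C2–C7 reconnected, contracting the ring to a cycloheptane.

*Forward step.* The substrate is the potassium alkoxide (KH, 18-crown-6) of (1S,2R,3R)-3-(tert-butyldimethylsilyloxy)-1-ethenyl-2-[(1E)-1-(4-methoxybenzyloxy)prop-1-en-2-yl]-4,4-dimethylcycloheptan-1-ol A4. It would undergo a [3,3] shift, and PhNTf2 would trap the C7 enolate. The product is (target numbering) (1R,2Z,4R,6Z)-1-(tert-butyldimethylsilyloxy)-4-(4-methoxybenzyloxy)-3,11,11-trimethylcycloundeca-2,6-dien-7-yl trifluoromethanesulfonate A5. Methyl cross-coupling and two deprotections would lead to 20.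

*In favour.*
- Ring expansion avoids the entropic cost of a medium-ring closure, and on this point it is better than the chosen plan.
- The rearrangement is charge-accelerated and stereospecific, passing chirality from C2 to C4.
- The triflate fixes the C6=C7 geometry.

*Against.*
- A chair analysis shows that the required outcome needs the cis-dialkenyl isomer. The C7–C8 bond must be equatorial, the C2–C1 ring bond axial (the price of a Z C2=C3), and the enol ether E. Other chair or boat arrays lead to other geometries.
- A4 carries three contiguous stereocentres beside a quaternary carbon plus a defined enol ether, so making it should cost more steps than the whole chosen route.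
- The C7 alkoxide and the C1 silyl ether stand 1,3, so silyl migration can compete.
- The medium-ring enolate can undergo transannular proton transfer before it is trapped.

*Comparison.* The ring-forming event is mechanistically the more reliable, but the difficulty is moved into the precursor. The number of endgame steps is about equal.

**Alternative 3:** Retrosynthetically C1 and C7 are reconnected, giving a trans-fused six–seven bicycle.

*Forward step.* The substrate is (1R,4R,6S,7R)-4-(tert-butyldimethylsilyloxy)-1-hydroxy-3,7,11,11-tetramethylbicyclo[5.4.0]undec-2-en-6-yl methanesulfonate A6. This is one consistent choice of descriptors, with a trans fusion and the equatorial C6 mesylate antiperiplanar to C1–C7. KOt-Bu would trigger a Grob fragmentation to (2Z,4R,6E)-4-(tert-butyldimethylsilyloxy)-3,7,11,11-tetramethylcycloundeca-2,6-dien-1-one A7. A 1,2-reduction would then give A3.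

*In favour.*
- Fragmentation, not cyclisation, delivers the medium ring, which is at least as dependable as any closure.
- E C6=C7 follows stereospecifically from ring stereochemistry.
- Z C2=C3 is inherited from a seven-membered ring, the same principle as in the chosen plan, so the two are equal there.

*Against.*
- A6 has four stereocentres, including a tertiary carbinol wedged between two quaternary carbons. Three of them are built only to be destroyed.
- A7 is a strained Z-enone with an acidic γ-position at C4, so the base can cost the C4 configuration or the alkene position.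
- C1 must then be set on a neopentylic enone by substrate or late reagent control, with no secured facial bias.

*Comparison.* It is stronger on C6=C7 and on the ring-opening mechanism. It is weaker on C1 and clearly longer.

Key step: step 11

Remark (numbering): the ring numbering of 24 (C1–C11) is used for all intermediates.
Remark (descriptors): in open-chain 15 the stereocentres are chain atoms C3 and C11 (ring C4 and C1). Chain atom C12 is an alkene carbon and cannot carry a descriptor, so the correct set is 3R,5E,11R.
Remark (ring count): step 11 forms one bond, so the ring count rises from one to two (bicyclo[7.3.2]). Two new circuits, seven- and eleven-membered, appear beside the surviving twelve-membered one.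
Assumption: 21, LiN(i-Pr)2 solution, both Grignard solutions and the oxazaborolidine are taken as purchased.

## Steps

Step 1
Reactants: 1 5-chloropent-1-yne
Product: 2 5-iodopent-1-yne
Conditions: NaI, acetone, reflux
Reagents that add atoms: sodium iodide [Na+].[I-]
Why: Finkelstein exchange driven by precipitation of NaCl; the iodide is needed because lithium ester enolates alkylate primary chlorides too slowly.

Step 2
Reactants: 3 methyl isobutyrate; 2 5-iodopent-1-yne
Product: 5 methyl 2,2-dimethylhept-6-ynoate, via lithium enolate 4 (not isolated)
Conditions: LiN(i-Pr)2, THF, −78 °C; then 2, DMPU, −78 °C to rt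
Reagents that add atoms: none
Why: SN2 alkylation of a fully substituted ester enolate forms C10–C11 and the quaternary C11; only one enolate is possible and a second alkylation cannot occur. Proton transfer from the alkyne should be slower than attack on a primary iodide and would only return the reactants.

Step 3
Reactants: 5 methyl 2,2-dimethylhept-6-ynoate
Product: 6 2,2-dimethylhept-6-ynal
Conditions: i-Bu2AlH (1.1 equiv), CH2Cl2, −78 °C; MeOH, then aq. potassium sodium tartrate
Reagents that add atoms: none
Why: Partial ester reduction; the α-quaternary centre stabilises the tetrahedral aluminium hemiacetal at −78 °C, so the aldehyde is released only on quenching. Aldehyde 6 has no α-hydrogen and is robust.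

Step 4
Reactants: 6 2,2-dimethylhept-6-ynal
Product: 7 racemic 4,4-dimethylnon-1-en-8-yn-3-ol
Conditions: CH2=CHMgBr (2.5 equiv), THF, −78 to 0 °C; aq. NH4Cl
Reagents that add atoms: vinylmagnesium bromide C=C[Mg]Br
Why: Grignard 1,2-addition to a non-enolisable aldehyde forms C1–C2. No stereocontrol is sought because C1 is reset in step 9; the alcohol is the stable, latent form of the vinyl ketone.

Step 5
Reactants: 7 racemic 4,4-dimethylnon-1-en-8-yn-3-ol; 8 ethylene oxide
Product: 11 (3E)-4,8,8-trimethylundeca-3,10-diene-1,9-diol (racemic at C9), via E-alkenyldimethylalane 9 (not isolated), via lithium alkenylalanate 10 (not isolated)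
Conditions: Me3Al (4 equiv), Cp2ZrCl2 (25 mol %), CH2Cl2, 0 °C to rt; volatiles removed; n-BuLi, hexane–THF, −78 to 0 °C; 8, 0 °C to rt; aq. potassium sodium tartrate
Reagents that add atoms: trimethylaluminium C[Al](C)C
Why: Negishi zirconium-catalysed methylalumination adds CH3 (to C7) and Al (to C6) syn across the terminal alkyne and so fixes the E geometry; the alanate opens ethylene oxide with retention at C6 and brings in C5–C4. The hydroxyl is only converted into an aluminium alkoxide, and the hindered C1 vinyl group should be far slower than a terminal alkyne.

Step 6
Reactants: 11 (3E)-4,8,8-trimethylundeca-3,10-diene-1,9-diol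
Product: 12 (3E)-9-hydroxy-4,8,8-trimethylundeca-3,10-dienal
Conditions: 2,2,6,6-tetramethylpiperidin-1-oxyl (10 mol %), PhI(OAc)2 (1.1 equiv), CH2Cl2, 0 °C to rt; used at once
Reagents that add atoms: none
Why: Oxoammonium (TEMPO) oxidation is strongly biased towards the unhindered primary alcohol and should leave the neopentylic secondary one. The medium contains no base, which should keep C6=C7 out of conjugation.

Step 7
Reactants: 12 (3E)-9-hydroxy-4,8,8-trimethylundeca-3,10-dienal
Product: 13 (5E)-2,6,10,10-tetramethyltrideca-1,5,12-triene-3,11-diol as the mixture of its four stereoisomers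
Conditions: CH2=C(CH3)MgBr (2.5 equiv), LaCl3·2LiCl (1 equiv), THF, −78 °C; aq. NH4Cl
Reagents that add atoms: isopropenylmagnesium bromide CC(=C)[Mg]Br
Why: Lanthanide-assisted Grignard 1,2-addition forms C3–C4; the salt activates the carbonyl and damps basicity, which should suppress enolisation of the β,γ-unsaturated aldehyde. The first equivalent only deprotonates the C1 hydroxyl, and no stereocontrol is needed.

Step 8
Reactants: 13 (5E)-2,6,10,10-tetramethyltrideca-1,5,12-triene-3,11-diol (stereoisomer mixture)
Product: 14 (5E)-2,6,10,10-tetramethyltrideca-1,5,12-triene-3,11-dione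
Conditions: Dess–Martin periodinane (3 equiv), NaHCO3, CH2Cl2, 0 °C; short silica plug, used at once
Reagents that add atoms: none
Why: Dess–Martin oxidation of both allylic alcohols under buffered, non-basic conditions merges four stereoisomers into one achiral compound. The vinyl ketone and the skipped enone are exposed only one step before they are consumed.

Step 9
Reactants: 14 (5E)-2,6,10,10-tetramethyltrideca-1,5,12-triene-3,11-dione
Product: 15 (3R,5E,11R)-2,6,10,10-tetramethyltrideca-1,5,12-triene-3,11-diol
Conditions: (S)-1-methyl-3,3-diphenyltetrahydro-1H,3H-pyrrolo[1,2-c][1,3,2]oxazaborole (40 mol %), BH3·SMe2 (1.6 equiv), THF, −40 to −20 °C, slow addition of 14; MeOH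
Reagents that add atoms: none
Why: Twofold Corey–Bakshi–Shibata reduction; the ketone binds the catalyst anti to its larger group, which is isopropenyl (against CH2) at C4 and tert-alkyl (against vinyl) at C1, so the S catalyst should give R at both centres. Two independent selective events enrich the enantiomer statistically and send errors into 1,4-trans diastereomers, which diverge in steps 10 and 11. Low temperature and near-stoichiometric borane guard against hydroboration.

Step 10
Reactants: 15 (3R,5E,11R)-2,6,10,10-tetramethyltrideca-1,5,12-triene-3,11-diol; 16 dichlorodiisopropylsilane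
Product: 18 (4R,6E,12R)-12-ethenyl-7,11,11-trimethyl-2,2-di(propan-2-yl)-4-(prop-1-en-2-yl)-1,3-dioxa-2-silacyclododec-6-ene, via C4 chlorosilyl ether 17 (not isolated)
Conditions: 15 added slowly to 16 (3 equiv), Et3N, 4-dimethylaminopyridine (5 mol %), CH2Cl2, −20 °C; filtration under Ar, excess 16 removed in vacuo; then syringe pump into imidazole, 4-dimethylaminopyridine (20 mol %), ClCH2CH2Cl (final 1 mM), 4 Å molecular sieves, 60 °C
Reagents that add atoms: none
Why: Silyl ether formation in two stages; the first chloride of 16 is much more reactive than the second, and inverse addition to excess 16 should silylate every unhindered C4–OH while the neopentylic C1–OH waits. With only hindered hydroxyls left, intramolecular closure at 1 mM should beat intermolecular silylation. Isopropyl groups are kept on silicon because they make the silaketal stable to chromatography and heat, while a bulkier pair would not close onto O1.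

Step 11
Reactants: 18 (4R,6E,12R)-12-ethenyl-7,11,11-trimethyl-2,2-di(propan-2-yl)-4-(prop-1-en-2-yl)-1,3-dioxa-2-silacyclododec-6-ene
Product: 19 (1R,3E,9R,13Z)-4,8,8,13-tetramethyl-11,11-di(propan-2-yl)-10,12-dioxa-11-silabicyclo[7.3.2]tetradeca-3,13-diene (the eleven-membered diene with O1 and O4 bridged by diisopropylsilylene)
Conditions: second-generation Hoveyda–Grubbs catalyst (H2IMes)Cl2Ru=CH(2-i-PrO-C6H4) (2 × 5 mol %), 1,4-benzoquinone (20 mol %), toluene (2 mM), 80 °C, Ar sparge
Reagents that add atoms: none
Why: Proposed new method: the ruthenium benzylidene exchanges with the only monosubstituted alkene, the C1 vinyl group, to give the C2 alkylidene; this adds [2+2] to the C4 isopropenyl group held close through C1–O–Si–O–C4, and cycloreversion of the ruthenacyclobutane leaves C2=C3 and Ru=CH2, which leaves as ethylene on turnover. The closest known reaction type is temporary silicon-tethered ring-closing metathesis of bis(allyloxy)silanes to Z-trisubstituted seven-membered silaketals; the untested element is that the two carbinol carbons are already linked by C5–C11, so closure runs transannularly across a twelve-membered ring. The seven-membered 1,3-dioxa-2-silacyclohept-5-ene closes as an ordinary tethered diene metathesis in which both alkenes shed their CH2 termini, and the eleven-membered carbocycle is closed by the same bond as a transannular partition of the twelve-membered circuit, giving a bicyclo[7.3.2] frame with C1 and C4 as bridgeheads. No stereocentre is formed; the only new stereoelement is the C2=C3 geometry, which the seven-membered ring fixes as Z because it cannot hold an E alkene. Site selectivity rests on C6=C7 being trisubstituted: its engagement would need either a fully substituted ruthenacycle carbon or a disubstituted alkylidene, both slower than attack on a 1,1-disubstituted alkene through a seven-ring array. Only the cis (1R,4R) silylene can place both alkenyl groups on the face away from the carbon bridge, so any 1,4-trans isomer left from step 9 would need an in,out bicycle and should stay behind. The gem-diisopropyl substitution narrows the O–Si–O angle and favours convergent rotamers; dilution and sparging suppress cross-metathesis and remove ethylene, and benzoquinone intercepts ruthenium hydrides that could isomerise the allylic silyl ethers.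

Step 12
Reactants: 19 bicyclic diisopropylsilylene
Product: 20 (1R,2Z,4R,6E)-3,7,11,11-tetramethylcycloundeca-2,6-diene-1,4-diol
Conditions: HF·pyridine, excess pyridine, THF, 0 °C to rt (plastic vessel); aq. NaHCO3
Reagents that add atoms: none
Why: Fluoride-driven cleavage of both Si–O bonds, paid for by the strong Si–F bonds. Extra pyridine buffers the medium so the bis-allylic diol does not ionise; no C–O bond is touched, so both configurations are retained.

Step 13
Reactants: 20 (1R,2Z,4R,6E)-3,7,11,11-tetramethylcycloundeca-2,6-diene-1,4-diol; 21 4-acetoxybenzoyl chloride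
Product: 22 (1R,2Z,4R,6E)-4-(4-acetoxybenzoyloxy)-3,7,11,11-tetramethylcycloundeca-2,6-dien-1-ol
Conditions: 21 (1.05 equiv), pyridine, 4-dimethylaminopyridine (5 mol %), CH2Cl2, −20 to 0 °C
Reagents that add atoms: none
Why: Nucleophile-catalysed acylation under kinetic control; C4–OH is flanked by a CH2 and an sp2 carbon, while C1–OH is neopentylic, so a limited amount of a bulky acyl chloride at low temperature should pick O4. The acid chloride is far more reactive than the aryl acetate within 21.

Step 14
Reactants: 22 (1R,2Z,4R,6E)-4-(4-acetoxybenzoyloxy)-3,7,11,11-tetramethylcycloundeca-2,6-dien-1-ol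
Product: 23 (1R,2Z,4R,6E)-1-acetoxy-4-(4-acetoxybenzoyloxy)-3,7,11,11-tetramethylcycloundeca-2,6-diene
Conditions: Ac2O, Et3N, 4-dimethylaminopyridine, CH2Cl2, rt
Reagents that add atoms: acetic anhydride CC(=O)OC(C)=O
Why: 4-Dimethylaminopyridine-catalysed acetyl transfer to the one remaining, hindered hydroxyl; no other nucleophilic site is left and the C–O bond at C1 is not involved.

Step 15
Reactants: 23 (1R,2Z,4R,6E)-1-acetoxy-4-(4-acetoxybenzoyloxy)-3,7,11,11-tetramethylcycloundeca-2,6-diene
Product: 24 (1R,2Z,4R,6E)-1-acetoxy-4-(4-hydroxybenzoyloxy)-3,7,11,11-tetramethylcycloundeca-2,6-diene (CNP0246761.3)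
Conditions: pyrrolidine (1.2 equiv), CH2Cl2, 0 °C; dilute aq. citric acid
Reagents that add atoms: none
Why: Chemoselective aminolysis of an aryl acetate; the para-acyl phenoxide is a far better leaving group than a secondary alkoxide. The neopentylic C1 acetate and the C4 alkyl benzoate should be inert to a secondary amine at 0 °C.

## Compound list

1 | 5-chloropent-1-yne | C#CCCCCl | starting material
2 | 5-iodopent-1-yne | C#CCCCI | intermediate
3 | methyl isobutyrate | COC(=O)C(C)C | starting material
4 | lithium enolate of methyl isobutyrate | COC(=C(C)C)O[Li] | intermediate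
5 | methyl 2,2-dimethylhept-6-ynoate | COC(=O)C(C)(C)CCCC#C | intermediate
6 | 2,2-dimethylhept-6-ynal | O=CC(C)(C)CCCC#C | intermediate
7 | racemic 4,4-dimethylnon-1-en-8-yn-3-ol | C=CC(O)C(C)(C)CCCC#C | intermediate
8 | ethylene oxide | C1CO1 | starting material
9 | E-alkenyldimethylalane (C1 oxygen as dimethylaluminium alkoxide) | C=CC(O[Al](C)C)C(C)(C)CCC/C(C)=C/[Al](C)C | intermediate
10 | lithium butyl(alkenyl)dimethylalanate | [Li+].C=CC(O[Al](C)C)C(C)(C)CCC/C(C)=C/[Al-](C)(C)CCCC | intermediate
11 | (3E)-4,8,8-trimethylundeca-3,10-diene-1,9-diol (racemic) | C=CC(O)C(C)(C)CCC/C(C)=C/CCO | intermediate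
12 | (3E)-9-hydroxy-4,8,8-trimethylundeca-3,10-dienal (racemic) | C=CC(O)C(C)(C)CCC/C(C)=C/CC=O | intermediate
13 | (5E)-2,6,10,10-tetramethyltrideca-1,5,12-triene-3,11-diol (four stereoisomers) | C=CC(O)C(C)(C)CCC/C(C)=C/CC(O)C(C)=C | intermediate
14 | (5E)-2,6,10,10-tetramethyltrideca-1,5,12-triene-3,11-dione | C=CC(=O)C(C)(C)CCC/C(C)=C/CC(=O)C(C)=C | intermediate
15 | (3R,5E,11R)-2,6,10,10-tetramethyltrideca-1,5,12-triene-3,11-diol | C=C[C@@H](O)C(C)(C)CCC/C(C)=C/C[C@@H](O)C(C)=C | intermediate
16 | dichlorodiisopropylsilane | CC(C)[Si](Cl)(Cl)C(C)C | starting material
17 | C4 chloro(diisopropyl)silyl ether of 15 | C=C[C@@H](O)C(C)(C)CCC/C(C)=C/C[C@@H](O[Si](Cl)(C(C)C)C(C)C)C(C)=C | intermediate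
18 | (4R,6E,12R)-12-ethenyl-7,11,11-trimethyl-2,2-di(propan-2-yl)-4-(prop-1-en-2-yl)-1,3-dioxa-2-silacyclododec-6-ene | C=C[C@H]1O[Si](C(C)C)(C(C)C)O[C@@H](C(C)=C)C/C=C(\C)CCCC1(C)C | intermediate
19 | (1R,3E,9R,13Z)-4,8,8,13-tetramethyl-11,11-di(propan-2-yl)-10,12-dioxa-11-silabicyclo[7.3.2]tetradeca-3,13-diene | [C@H]12/C=C(/C)[C@H](O[Si](C(C)C)(C(C)C)O1)C/C=C(\C)CCCC2(C)C | intermediate
20 | (1R,2Z,4R,6E)-3,7,11,11-tetramethylcycloundeca-2,6-diene-1,4-diol | O[C@@H]1/C=C(/C)[C@H](O)C/C=C(\C)CCCC1(C)C | intermediate
21 | 4-acetoxybenzoyl chloride | CC(=O)Oc1ccc(cc1)C(Cl)=O | starting material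
22 | (1R,2Z,4R,6E)-4-(4-acetoxybenzoyloxy)-3,7,11,11-tetramethylcycloundeca-2,6-dien-1-ol | O[C@@H]1/C=C(/C)[C@H](OC(=O)c2ccc(OC(C)=O)cc2)C/C=C(\C)CCCC1(C)C | intermediate
23 | (1R,2Z,4R,6E)-1-acetoxy-4-(4-acetoxybenzoyloxy)-3,7,11,11-tetramethylcycloundeca-2,6-diene | CC(=O)O[C@@H]1/C=C(/C)[C@H](OC(=O)c2ccc(OC(C)=O)cc2)C/C=C(\C)CCCC1(C)C | intermediate
24 | (1R,2Z,4R,6E)-1-acetoxy-4-(4-hydroxybenzoyloxy)-3,7,11,11-tetramethylcycloundeca-2,6-diene | CC(=O)O[C@@H]1/C=C(/C)[C@H](OC(=O)c2ccc(O)cc2)C/C=C(\C)CCCC1(C)C | target

## Step count and least certain steps

Total steps: 15. Longest linear sequence: 15 (1 to 24).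

**Step 11 (key step, carries the label).**

*What may go wrong.* Loading of ruthenium on a vinyl group wedged between a silyloxy carbon and the quaternary C11 may be slow. The twelve-membered ring may also rest in conformers that hold the two alkenyl groups apart. Several processes could then overtake closure: catalyst decay, intermolecular metathesis, attack of the alkylidene on C6=C7 with loss of the macrocycle, or hydride-induced migration of the allylic alkenes.

*Fallback (known chemistry).* The ring is closed at C3–C4 by an intramolecular Nozaki–Hiyama–Kishi reaction. The fallback leaves the route at 6 and rejoins it at 20.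
- Aldehyde 6 and 1-propynylmagnesium bromide give racemic 5,5-dimethyldeca-2,9-diyn-4-ol F1.
- Dess–Martin oxidation gives 5,5-dimethyldeca-2,9-diyn-4-one F2.
- Reduction with the S oxazaborolidine and BH3·SMe2 (tert-alkyl large, alkynyl small) gives (4S)-5,5-dimethyldeca-2,9-diyn-4-ol F3. Its arrangement in space is that of 1R in the target; the descriptor changes only because alkynyl outranks tert-alkyl.
- The conditions of step 5, which act on the terminal alkyne only, give (3E,9S)-4,8,8-trimethyldodec-3-en-10-yne-1,9-diol F4.
- Hydroxyl-directed trans-hydroalumination with NaAlH2(OCH2CH2OMe)2, followed by I2, gives (3E,9R,10Z)-11-iodo-4,8,8-trimethyldodeca-3,10-diene-1,9-diol F5.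
- The conditions of step 6 give (3E,9R,10Z)-9-hydroxy-11-iodo-4,8,8-trimethyldodeca-3,10-dienal F6.
- CrCl2 with catalytic NiCl2 in DMSO–THF at high dilution closes C3–C4 with retention of the alkene geometry to give 20.

The C4 configuration is not secured in this closure. The epimer (1R,2Z,4S,6E)-3,7,11,11-tetramethylcycloundeca-2,6-diene-1,4-diol F7 would have to be separated.

**Step 10.**

*What may go wrong.* Attack of the neopentylic hydroxyl on a hindered chlorosilane may be slow. At millimolar dilution that gives hydrolysis by traces of water and intermolecular silylation (oligomerisation) time to compete. Incomplete site selection in the first stage would cap O1.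

*Fallback, from 15 back to 18.* Silicon is introduced as a hydridosilane that can be purified and is activated only afterwards. Chlorodiisopropylsilane and imidazole at −20 °C give the C4 diisopropylsilyl (Si–H) ether of 15 F8, which is chromatographed. N-Bromosuccinimide in CH2Cl2 at 0 °C converts Si–H into the more electrophilic C4 bromo(diisopropyl)silyl ether of 15 F9. Its solution is added slowly to Et3N and 4-dimethylaminopyridine in dilute CH2Cl2 to give 18.

**Step 9.**

*What may go wrong.*
- Facial selectivity may be incomplete at either ketone (vinyl against tert-alkyl, isopropenyl against allylic CH2).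
- The vinyl ketone may suffer conjugate reduction or hydroboration.
- C6=C7 may migrate into conjugation before reduction.

*Fallback, from 6 back to 15.* Both enones are avoided, and each carbinol is set in the C–C bond-forming event by catalytic asymmetric Nozaki–Hiyama–Kishi addition. The system is CrCl2, a chiral oxazoline–sulfonamide ligand, catalytic NiCl2, Mn and Cp2ZrCl2. Aldehyde 6 and vinyl bromide give (3R)-4,4-dimethylnon-1-en-8-yn-3-ol F10. The conditions of steps 5 and 6 give (3E,9R)-4,8,8-trimethylundeca-3,10-diene-1,9-diol F11 and (3E,9R)-9-hydroxy-4,8,8-trimethylundeca-3,10-dienal F12. 2-Bromopropene, with the ligand enantiomer that delivers 3R, then gives 15.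

**Step 5.**

*What may go wrong.*
- The aluminium alkoxide may retard carbometalation.
- The C1 vinyl group may be metalated.
- Alkenyl transfer from the alanate may be inefficient, with butyl or methyl transfer to the epoxide competing.

*Fallback, from 7 back to 11.* The alkenylalane is quenched with I2 to give isolable (8E)-9-iodo-4,4,8-trimethylnona-1,8-dien-3-ol F13. After deprotonation with n-BuLi and iodine–lithium exchange with t-BuLi (Et2O, −78 °C), the alkenyllithium opens 8 in the presence of BF3·OEt2 to give 11.

**Step 7 (with the aldehyde from step 6).**

*What may go wrong.* The Grignard reagent may enolise the aldehyde, and C6=C7 may migrate into conjugation.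

*Fallback, from 12 back to 13.* The basic organomagnesium is replaced by a non-basic organochromium reagent, that is, a Nozaki–Hiyama–Kishi addition of 2-bromopropene with CrCl2 and catalytic NiCl2 in DMF at rt. This tolerates the free hydroxyl and enolisable aldehydes and makes no compound outside the list (entry F0).

## Further compounds

F1 | step 11 | racemic 5,5-dimethyldeca-2,9-diyn-4-ol | CC#CC(O)C(C)(C)CCCC#C
F2 | step 11 | 5,5-dimethyldeca-2,9-diyn-4-one | CC#CC(=O)C(C)(C)CCCC#C
F3 | step 11 | (4S)-5,5-dimethyldeca-2,9-diyn-4-ol | CC#C[C@@H](O)C(C)(C)CCCC#C
F4 | step 11 | (3E,9S)-4,8,8-trimethyldodec-3-en-10-yne-1,9-diol | CC#C[C@@H](O)C(C)(C)CCC/C(C)=C/CCO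
F5 | step 11 | (3E,9R,10Z)-11-iodo-4,8,8-trimethyldodeca-3,10-diene-1,9-diol | C/C(I)=C/[C@@H](O)C(C)(C)CCC/C(C)=C/CCO
F6 | step 11 | (3E,9R,10Z)-9-hydroxy-11-iodo-4,8,8-trimethyldodeca-3,10-dienal | C/C(I)=C/[C@@H](O)C(C)(C)CCC/C(C)=C/CC=O
F7 | step 11 | (1R,2Z,4S,6E)-3,7,11,11-tetramethylcycloundeca-2,6-diene-1,4-diol | O[C@@H]1/C=C(/C)[C@@H](O)C/C=C(\C)CCCC1(C)C
F8 | step 10 | C4 diisopropylsilyl (Si–H) ether of 15 | C=C[C@@H](O)C(C)(C)CCC/C(C)=C/C[C@@H](O[SiH](C(C)C)C(C)C)C(C)=C
F9 | step 10 | C4 bromo(diisopropyl)silyl ether of 15 | C=C[C@@H](O)C(C)(C)CCC/C(C)=C/C[C@@H](O[Si](Br)(C(C)C)C(C)C)C(C)=C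
F10 | step 9 | (3R)-4,4-dimethylnon-1-en-8-yn-3-ol | C=C[C@@H](O)C(C)(C)CCCC#C
F11 | step 9 | (3E,9R)-4,8,8-trimethylundeca-3,10-diene-1,9-diol | C=C[C@@H](O)C(C)(C)CCC/C(C)=C/CCO
F12 | step 9 | (3E,9R)-9-hydroxy-4,8,8-trimethylundeca-3,10-dienal | C=C[C@@H](O)C(C)(C)CCC/C(C)=C/CC=O
F13 | step 5 | (8E)-9-iodo-4,4,8-trimethylnona-1,8-dien-3-ol (racemic) | C=CC(O)C(C)(C)CCC/C(C)=C/I
F0 | step 7 | none | none
A1 | alternative 1 | (2Z,4R,6E,9E)-4-(tert-butyldimethylsilyloxy)-11-chloro-3,7,11-trimethyldodeca-2,6,9-trienal | O=C/C=C(/C)[C@H](O[Si](C)(C)C(C)(C)C)C/C=C(\C)C/C=C/C(C)(C)Cl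
A2 | alternative 1 | (1R,2Z,4R,6E,9E)-4-(tert-butyldimethylsilyloxy)-3,7,11,11-tetramethylcycloundeca-2,6,9-trien-1-ol | O[C@@H]1/C=C(/C)[C@H](O[Si](C)(C)C(C)(C)C)C/C=C(\C)C/C=C/C1(C)C
A3 | alternative 1 | (1R,2Z,4R,6E)-4-(tert-butyldimethylsilyloxy)-3,7,11,11-tetramethylcycloundeca-2,6-dien-1-ol | O[C@@H]1/C=C(/C)[C@H](O[Si](C)(C)C(C)(C)C)C/C=C(\C)CCCC1(C)C
A4 | alternative 2 | (1S,2R,3R)-3-(tert-butyldimethylsilyloxy)-1-ethenyl-2-[(1E)-1-(4-methoxybenzyloxy)prop-1-en-2-yl]-4,4-dimethylcycloheptan-1-ol | O[C@]1(C=C)CCCC(C)(C)[C@H](O[Si](C)(C)C(C)(C)C)[C@H]1/C(C)=C/OCc2ccc(OC)cc2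
A5 | alternative 2 | (1R,2Z,4R,6Z)-1-(tert-butyldimethylsilyloxy)-4-(4-methoxybenzyloxy)-3,11,11-trimethylcycloundeca-2,6-dien-7-yl trifluoromethanesulfonate (target numbering) | CC(C)(C)[Si](C)(C)O[C@@H]1/C=C(/C)[C@H](OCc2ccc(OC)cc2)C/C=C(\OS(=O)(=O)C(F)(F)F)CCCC1(C)C
A6 | alternative 3 | (1R,4R,6S,7R)-4-(tert-butyldimethylsilyloxy)-1-hydroxy-3,7,11,11-tetramethylbicyclo[5.4.0]undec-2-en-6-yl methanesulfonate | O[C@@]12C=C(C)[C@H](O[Si](C)(C)C(C)(C)C)C[C@H](OS(C)(=O)=O)[C@@]1(C)CCCC2(C)C
A7 | alternative 3 | (2Z,4R,6E)-4-(tert-butyldimethylsilyloxy)-3,7,11,11-tetramethylcycloundeca-2,6-dien-1-one | O=C1/C=C(/C)[C@H](O[Si](C)(C)C(C)(C)C)C/C=C(\C)CCCC1(C)C
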